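Assumption: the target is one enol tautomer of a 2-acylcyclohexane-1,3,5-trione; the tautomers interconvert freely, and all dearomatized compounds are written in the tautomer of the given SMILES.

## Analysis of the target

- The target is a dearomatized acylphloroglucinol: a cyclohexa-2,4-dien-1-one ring with the ketone at C1, a 2-methylpropanoyl group on C2, enolic hydroxyls on C3 and C5, a five-carbon side chain on C4, and two prenyl groups on the quaternary carbon C6. The side chain is numbered C1' (bound to C4), C2' and C3'.
- C6 carries two identical groups and is achiral. The only stereocenters are the contiguous carbinol carbons C1' and C2', both S, which is the threo relationship.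
- C2' is an ordinary secondary carbinol next to an isopropyl group. It maps atom for atom, with the same descriptor, on C2 of the commercial hydroxy acid 4.
- C1' is different. It is bound to ring carbon C4, which lies between the enolic carbons C3 and C5, so the C1'–O bond can ionize to a quinone-methide-type cation. Its configuration is therefore labile to acid and, as a free carbinol, to base.
- The two prenyl double bonds are the most electron-rich alkenes of the molecule. They rule out any late dihydroxylation, epoxidation or hydrogenolysis and do not tolerate strong acid.
- The ring is an easily oxidized vinylogous acid and a C- and O-ambident nucleophile.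
- The difficulty is order and selectivity, not size. A threo diol has to be placed on the most nucleophilic and most ionizable position of the ring, with control of C1', without touching two prenyl groups and three acidic hydroxyls.
- The feature the plan exploits: the C4–C1' bond joins a nucleophilic ring carbon to a carbon flanked by the oxygenated C2'. At the aldehyde oxidation level, C1', C2' and their two oxygens close into a five-membered 1,3-dioxolane ring in which C1' is an oxocarbenium carbon. A ring of that size accepts the arene only trans to the isopropyl group, which is the threo arrangement, whatever the configuration of the precursor at C1'.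

## Retrosynthetic reasoning

**13 to 12.** The last disconnection is the unmasking of the diol: the two C–O bonds from the C1' and C2' oxygens to an isopropylidene carbon. Keeping the diol in the five-membered ketal until the end means the ionizable C1' carbinol is never free during base treatment or alkylation. The forward step must hydrolyse a ketal without ionizing C1' and without protonating the prenyl alkenes.

**12 to 9 and two equivalents of 10.** Both C6–CH2 bonds are cut. C6 is achiral and is the only unsubstituted nuclear carbon of 9, so the first alkylation has no regiochemical choice. Placing the prenyl groups after the key step keeps the two most electron-rich alkenes away from the Lewis acid and the cation of that step. The forward reaction must alkylate carbon rather than oxygen twice, the second time at the prenylated carbon of 11 and not at the carbon carrying the branched dioxolanyl group.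

**9 to 3 and 7 (key disconnection).** The C4–C1' bond between ring and side chain is cut, not the two C–O bonds of the diol. This divides the skeleton into the achiral arene 3, with two equivalent nucleophilic CH positions, and the small electrophile 7, whose only fixed stereocenter is the future C2'. The future C1' is the acetal carbon of 7 and need not be controlled in advance. No alkene has to be built and oxidized, no phenol has to be protected, and C1' is set by a ring constraint. The forward reaction must generate cation 8 from either epimer of 7 and deliver 3 anti to the isopropyl group.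

**7 to 5 to 4.** The acyloxy group at the acetal carbon of 7 is traced to the lactone carbonyl of 5, a change of one hydride through 6. The ketal of 5 is traced to the hydroxyl and carboxyl groups of 4. Compound 4 already holds all five side-chain carbons and the S configuration of C2'. The forward reaction must stop the reduction of the lactone at the lactol stage and trap it.

**3 to 1 and 2.** The aryl–acyl bond is cut. A Friedel–Crafts acylation of the symmetric triol 1 with 2 gives the ring with its full oxygen pattern in one step.

## Alternatives that were turned down

**Alternative 1:** the textbook route.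
- Disconnection: both C–O bonds of the diol, by Sharpless asymmetric dihydroxylation of an (E)-alkene, with the prenyl groups added afterwards.
- Forward key step: the tris(methoxymethyl) ether A1 of the (E)-3-methylbut-1-enyl arene (from 3 by formylation, protection and olefination) is dihydroxylated with the (DHQ)2PHAL ligand to the (1S,2S)-diol A2.
- Reasons against:
  - The dihydroxylation cannot be late, because the prenyl alkenes would react first.
  - It cannot be run on a free acylphloroglucinol. Alkaline K3Fe(CN)6 oxidizes the polyphenol, and an ortho-hydroxystyrene cyclizes or tautomerizes. Three phenol protecting groups are therefore needed.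
  - Removing them requires acid in the presence of a benzylic diol flanked by two ortho oxygens, the worst case for ionization at C1'.
  - The E-selective olefination of a 2,6-dioxygenated benzaldehyde and the face selectivity on a twisted di-ortho-substituted aryl alkene are both open.
  - The route needs about ten steps, nearly half of them protecting-group and oxidation-level handling.

**Alternative 2:** the same C4–C1' bond, made as a carbonyl addition under acyclic control.
- Forward key step: the magnesium phenoxide of 3 adds through its ortho carbon to the α-benzyloxy aldehyde A3 (from 4 by esterification, O-benzylation and partial reduction) to give the threo adduct A4 through a five-membered chelate.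
- Reasons against:
  - The threo isomer is the chelation product and needs a chelating ether on the C2' oxygen. Such an ether cannot be removed later without hydrogenolysis (prenyl groups) or strong Lewis acid (C1').
  - A silyl ether, which could be removed, steers to the Felkin–Anh erythro isomer.
  - A3 can epimerize at its α-carbon.
  - The selectivity rests on a kinetic competition between two open transition states. The cyclic cation of the chosen route makes the same bond with ring-enforced trans selectivity and a self-correcting pathway.
  - It costs three steps to A3 and one deprotection.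

**Alternative 3:** the ring itself, by a skeletal isomerization.
- Disconnection: the ring bond C1–C2, next to a carbonyl flanking C6.
- Forward key step: the 3,3-diprenylpyran-2,4-dione A5 (by double C-prenylation of a commercial hydroxypyranone) is opened by methoxide and recloses by a Claisen-type condensation to the symmetric trione A6. C-Acylation gives A7, which is then joined to 7.
- Reasons against:
  - All six ring carbons with the right oxygen pattern come at no cost in 1, so three steps are spent on something that is not the hard part.
  - C- versus O-selectivity arises twice more.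
  - The fragment union would have to run on A7 in the presence of two prenyl groups. These are π-nucleophiles toward cation 8 (Prins-type capture) and are acid-sensitive, and the nucleophilic carbon of A7 is less reactive than that of 3.
  - Direct gem-diprenylation of 3 to A7 is no escape, since 3,5- and 3,3-dialkylation compete.

Key step: step 4

## Route

Step 1
Reactants: 1 phloroglucinol (benzene-1,3,5-triol); 2 isobutyryl chloride (2-methylpropanoyl chloride)
Product: 3 phlorisobutyrophenone (2-methyl-1-(2,4,6-trihydroxyphenyl)propan-1-one)
Conditions: AlCl3 (4 equiv), CH2Cl2/MeNO2, 0 °C to 40 °C; then ice, 1 M HCl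
Reagents that add atoms: none
Why: Friedel–Crafts acylation of the threefold activated arene; the aryl ketone formed is deactivated and held as an aluminium chelate, so the reaction should stop at monoacylation; no stereocenter is involved.

Step 2
Reactants: 4 (S)-2-hydroxy-3-methylbutanoic acid
Product: 5 (5S)-2,2-dimethyl-5-(propan-2-yl)-1,3-dioxolan-4-one
Conditions: Me2C(OMe)2 (3 equiv), TsOH·H2O (cat.), acetone, 25 °C
Reagents that add atoms: 2,2-dimethoxypropane, COC(C)(C)OC
Why: Acid-catalysed transketalization of an α-hydroxy acid to its 1,3-dioxolan-4-one; no bond to the stereocenter is broken and nothing enolizes under these conditions, so the S configuration of 4 is carried into C5 of 5.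

Step 3
Reactants: 5 (5S)-2,2-dimethyl-5-(propan-2-yl)-1,3-dioxolan-4-one
Product: 7 (5S)-2,2-dimethyl-5-(propan-2-yl)-1,3-dioxolan-4-yl acetate (both C4 epimers), via aluminium lactolate 6 (not isolated)
Conditions: iBu2AlH (1.15 equiv), CH2Cl2, −78 °C; then pyridine, DMAP, Ac2O, −78 °C to 0 °C; aq potassium sodium tartrate
Reagents that add atoms: acetic anhydride, CC(=O)OC(C)=O; diisobutylaluminium hydride, CC(C)C[AlH]CC(C)C (hydride in 7, aluminium only in 6)
Why: Reductive acetylation of a lactone: iBu2AlH adds once at −78 °C to give the stable tetrahedral aluminium lactolate 6, which is acetylated in the flask before it can open to the aldehyde; C5 is untouched, and the new acetal carbon C4 forms as a mixture of epimers that does not matter because both converge on one cation in step 4.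

Step 4
Reactants: 3 phlorisobutyrophenone; 7 (5S)-2,2-dimethyl-5-(propan-2-yl)-1,3-dioxolan-4-yl acetate (both C4 epimers)
Product: 9 2-methyl-1-{2,4,6-trihydroxy-3-[(4S,5S)-2,2-dimethyl-5-(propan-2-yl)-1,3-dioxolan-4-yl]phenyl}propan-1-one, via 1,3-dioxolan-4-ylium ion 8 (not isolated)
Conditions: Sc(OTf)3 (0.2 equiv), 3 (2 equiv), MeCN, 4 Å MS, −20 °C to 20 °C
Reagents that add atoms: none
Why: Sc(OTf)3 ionizes both C4 epimers of 7 with loss of the acyloxy group to the one planar 1,3-dioxolan-4-ylium ion 8, which is attacked by one of the two equivalent, doubly hydroxyl-flanked nuclear carbons of 3 in a Friedel–Crafts alkylation, followed by rearomatization. The closest known reaction type is the Lewis-acid-promoted aryl C-glycosylation of acylphloroglucinols with anomeric acetates, together with the substitution of cyclic α-acetoxy ethers by carbon nucleophiles. The step forms the C4–C1' bond of the target and closes no ring, since the dioxolane that controls it is already present. The new stereocenter (C4 of the dioxolane, C1' of the target) is controlled by the adjacent C5 stereocenter that comes from 4: the arene should approach the five-membered cation anti to the isopropyl group and give the trans-(4S,5S) ketal, which is the threo diol in masked form. The step is stereoconvergent twice over, because the epimeric acetates share one cation and because any cis adduct can re-ionize at its benzylic C–O bond under the Lewis acid and reclose to the more stable trans-dioxolane. C- over O-alkylation is secured by reversibility, since O-alkylation is undone under the Lewis acid and drains to carbon as in an O-to-C glycoside rearrangement. Mono- over dialkylation is secured by the excess of 3 and by the bulk of the first substituent. The configuration at C5 survives only if capture of 8 outruns loss of its C5 proton, which is why the medium is kept cold, free of base and rich in nucleophile.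

Step 5
Reactants: 9 2-methyl-1-{2,4,6-trihydroxy-3-[(4S,5S)-2,2-dimethyl-5-(propan-2-yl)-1,3-dioxolan-4-yl]phenyl}propan-1-one; 10 prenyl bromide (1-bromo-3-methylbut-2-ene)
Product: 12 3,5-dihydroxy-4-[(4S,5S)-2,2-dimethyl-5-(propan-2-yl)-1,3-dioxolan-4-yl]-2-(2-methylpropanoyl)-6,6-bis(3-methylbut-2-en-1-yl)cyclohexa-2,4-dien-1-one, via monoprenyl phenol 11 (not isolated)
Conditions: NaOMe (3.2 equiv), 10 (2.3 equiv), MeOH, −15 °C to 0 °C; then aq NaH2PO4
Reagents that add atoms: none
Why: Dearomative double C-alkylation of an acylphloroglucinol polyanion with an allylic halide, a known reaction type: the first prenyl group goes to the only free nuclear carbon (11), the second to the same carbon, now the most electron-rich and far less hindered than the carbon carrying the branched dioxolanyl group, which creates the achiral quaternary C6 and the vinylogous acid. The hydrogen-bonding solvent favours C- over O-alkylation, and the base-stable ketal keeps C1' and C2' untouched.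

Step 6
Reactants: 12 3,5-dihydroxy-4-[(4S,5S)-2,2-dimethyl-5-(propan-2-yl)-1,3-dioxolan-4-yl]-2-(2-methylpropanoyl)-6,6-bis(3-methylbut-2-en-1-yl)cyclohexa-2,4-dien-1-one
Product: 13 3,5-dihydroxy-4-[(1S,2S)-1,2-dihydroxy-3-methylbutyl]-2-(2-methylpropanoyl)-6,6-bis(3-methylbut-2-en-1-yl)cyclohexa-2,4-dien-1-one (target)
Conditions: AcOH/H2O/THF (3:1:1), 35 °C
Reagents that add atoms: none
Why: Acid-catalysed ketal hydrolysis through the tertiary oxocarbenium ion of the isopropylidene carbon; neither C–O bond at C1' or C2' is broken, so the (1S,2S) configuration set in step 4 should be retained, and acid of this strength should not protonate the prenyl double bonds.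

## Compound list

1 | phloroglucinol (benzene-1,3,5-triol) | Oc1cc(O)cc(O)c1 | starting material
2 | isobutyryl chloride (2-methylpropanoyl chloride) | CC(C)C(Cl)=O | starting material
3 | phlorisobutyrophenone, 2-methyl-1-(2,4,6-trihydroxyphenyl)propan-1-one | CC(C)C(=O)c1c(O)cc(O)cc1O | intermediate
4 | (S)-2-hydroxy-3-methylbutanoic acid | CC(C)[C@H](O)C(=O)O | starting material
5 | (5S)-2,2-dimethyl-5-(propan-2-yl)-1,3-dioxolan-4-one | CC(C)[C@@H]1OC(C)(C)OC1=O | intermediate
6 | diisobutylaluminium (5S)-2,2-dimethyl-5-(propan-2-yl)-1,3-dioxolan-4-olate, aluminium lactolate formed in the flask, both C4 epimers | CC(C)C[Al](CC(C)C)OC1OC(C)(C)O[C@H]1C(C)C | intermediate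
7 | (5S)-2,2-dimethyl-5-(propan-2-yl)-1,3-dioxolan-4-yl acetate, both C4 epimers | CC(=O)OC1OC(C)(C)O[C@H]1C(C)C | intermediate
8 | (5S)-2,2-dimethyl-5-(propan-2-yl)-1,3-dioxolan-4-ylium ion, formed in the flask | CC(C)[C@@H]1OC(C)(C)[O+]=C1 | intermediate
9 | 2-methyl-1-{2,4,6-trihydroxy-3-[(4S,5S)-2,2-dimethyl-5-(propan-2-yl)-1,3-dioxolan-4-yl]phenyl}propan-1-one | CC(C)C(=O)c1c(O)cc(O)c([C@@H]2OC(C)(C)O[C@H]2C(C)C)c1O | intermediate
10 | prenyl bromide (1-bromo-3-methylbut-2-ene) | CC(C)=CCBr | starting material
11 | 2-methyl-1-{2,4,6-trihydroxy-3-[(4S,5S)-2,2-dimethyl-5-(propan-2-yl)-1,3-dioxolan-4-yl]-5-(3-methylbut-2-en-1-yl)phenyl}propan-1-one, formed in the flask | CC(C)C(=O)c1c(O)c(CC=C(C)C)c(O)c([C@@H]2OC(C)(C)O[C@H]2C(C)C)c1O | intermediate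
12 | 3,5-dihydroxy-4-[(4S,5S)-2,2-dimethyl-5-(propan-2-yl)-1,3-dioxolan-4-yl]-2-(2-methylpropanoyl)-6,6-bis(3-methylbut-2-en-1-yl)cyclohexa-2,4-dien-1-one | CC(C)=CCC1(CC=C(C)C)C(=O)C(C(=O)C(C)C)=C(O)C([C@@H]2OC(C)(C)O[C@H]2C(C)C)=C1O | intermediate
13 | 3,5-dihydroxy-4-[(1S,2S)-1,2-dihydroxy-3-methylbutyl]-2-(2-methylpropanoyl)-6,6-bis(3-methylbut-2-en-1-yl)cyclohexa-2,4-dien-1-one | CC(C)=CCC1(CC=C(C)C)C(=O)C(C(=O)C(C)C)=C(O)C([C@H](O)[C@@H](O)C(C)C)=C1O | target

## Step count and risk

Total step count: 6. Longest linear sequence: 5 steps (4 to 5 to 7 to 9 to 12 to 13); the arene branch (1 to 3) adds one step.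

**Step 4 (key step).**
- What may go wrong:
  - Incomplete facial selectivity on cation 8.
  - Loss of the C5 proton from 8 (elimination to an enediol ketal), which would erode enantiopurity on reprotonation.
  - A second alkylation of the product at its remaining nuclear carbon.
  - Transfer of the ketal to a phenolic oxygen under the Lewis acid.
- Fallback, from 5 and 3, back to the route at 9:
  - 5 is reduced with iBu2AlH (CH2Cl2, −78 °C, aqueous potassium sodium tartrate work-up) to the lactol (5S)-2,2-dimethyl-5-(propan-2-yl)-1,3-dioxolan-4-ol F1, a masked α-hydroxy aldehyde.
  - The bromomagnesium phenoxide of 3 (EtMgBr, Et2O/CH2Cl2) adds through its ortho carbon to the open aldehyde form of F1. This is a metal-phenoxide-directed ortho-hydroxyalkylation, a carbonyl addition inside a magnesium chelate with no free cation, so C2' cannot be lost by elimination.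
  - The isopropylidene group is lost on work-up, giving 1-{3-[(2S)-1,2-dihydroxy-3-methylbutyl]-2,4,6-trihydroxyphenyl}-2-methylpropan-1-one F2 as a mixture at C1'.
  - F2 is re-ketalized with 2,2-dimethoxypropane and camphorsulfonic acid under equilibrating conditions. The benzylic C1'–O bond of this phloroglucinol ionizes reversibly under acid, and the trans-dioxolane is the thermodynamic sink, so both C1' epimers should drain into 9.

**Step 5.**
- What may go wrong:
  - O-alkylation.
  - Alkylation at the carbon that carries the dioxolanyl group.
  - Under- or over-alkylation.
  - Base-induced ionization at C1' with capture of methoxide.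
- Fallback, from 9, back to the route at 12:
  - 9 is diallylated at its free nuclear carbon with allyl methyl carbonate and Pd(PPh3)4 (THF, 20 °C). In this Tsuji–Trost allylation O-allyl products are re-ionized by the catalyst and funnel to carbon. The product is the 6,6-diallyl dienone 3,5-dihydroxy-4-[(4S,5S)-2,2-dimethyl-5-(propan-2-yl)-1,3-dioxolan-4-yl]-2-(2-methylpropanoyl)-6,6-di(prop-2-en-1-yl)cyclohexa-2,4-dien-1-one F3.
  - Double cross-metathesis of F3 with 2-methylbut-2-ene (second-generation Grubbs catalyst, CH2Cl2, 40 °C) converts both allyl groups into prenyl groups and returns 12.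

**Step 6.**
- What may go wrong:
  - Acid-induced ionization at C1' with epimerization on re-addition of water.
  - Cyclodehydration of the C2' hydroxyl onto the enolic C3 or C5.
  - Acid-induced cyclization of a prenyl group onto an enol oxygen.
- Fallback, from 9, back to the route at 13:
  - The ketal is hydrolysed at the aromatic stage (AcOH/H2O) to 1-{3-[(1S,2S)-1,2-dihydroxy-3-methylbutyl]-2,4,6-trihydroxyphenyl}-2-methylpropan-1-one F4. Any C1' epimer formed there can be sent back through an equilibrating ketalization to 9 and recycled.
  - F4 is gem-diprenylated with 10 in aqueous KOH at 0 °C, where only the phenoxide carbons are alkylated and the aliphatic diol stays neutral. The base-mediated prenylation then becomes the last step, and 13 is reached without any acid treatment of the dearomatized product.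

## Further compounds

F1 | step 4 | (5S)-2,2-dimethyl-5-(propan-2-yl)-1,3-dioxolan-4-ol, both C4 epimers | CC(C)[C@@H]1OC(C)(C)OC1O
F2 | step 4 | 1-{3-[(2S)-1,2-dihydroxy-3-methylbutyl]-2,4,6-trihydroxyphenyl}-2-methylpropan-1-one, both C1' epimers | CC(C)C(=O)c1c(O)cc(O)c(C(O)[C@@H](O)C(C)C)c1O
F3 | step 5 | 3,5-dihydroxy-4-[(4S,5S)-2,2-dimethyl-5-(propan-2-yl)-1,3-dioxolan-4-yl]-2-(2-methylpropanoyl)-6,6-di(prop-2-en-1-yl)cyclohexa-2,4-dien-1-one | C=CCC1(CC=C)C(=O)C(C(=O)C(C)C)=C(O)C([C@@H]2OC(C)(C)O[C@H]2C(C)C)=C1O
F4 | step 6 | 1-{3-[(1S,2S)-1,2-dihydroxy-3-methylbutyl]-2,4,6-trihydroxyphenyl}-2-methylpropan-1-one | CC(C)C(=O)c1c(O)cc(O)c([C@H](O)[C@@H](O)C(C)C)c1O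
A1 | alternative 1 | 2-methyl-1-{2,4,6-tris(methoxymethoxy)-3-[(E)-3-methylbut-1-en-1-yl]phenyl}propan-1-one | CC(C)C(=O)c1c(OCOC)cc(OCOC)c(/C=C/C(C)C)c1OCOC
A2 | alternative 1 | 1-{3-[(1S,2S)-1,2-dihydroxy-3-methylbutyl]-2,4,6-tris(methoxymethoxy)phenyl}-2-methylpropan-1-one | CC(C)C(=O)c1c(OCOC)cc(OCOC)c([C@H](O)[C@@H](O)C(C)C)c1OCOC
A3 | alternative 2 | (S)-2-(benzyloxy)-3-methylbutanal | CC(C)[C@H](OCc1ccccc1)C=O
A4 | alternative 2 | 1-{3-[(1S,2S)-2-(benzyloxy)-1-hydroxy-3-methylbutyl]-2,4,6-trihydroxyphenyl}-2-methylpropan-1-one | CC(C)C(=O)c1c(O)cc(O)c([C@H](O)[C@@H](OCc2ccccc2)C(C)C)c1O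
A5 | alternative 3 | 6-methyl-3,3-bis(3-methylbut-2-en-1-yl)-2H-pyran-2,4(3H)-dione | CC1=CC(=O)C(CC=C(C)C)(CC=C(C)C)C(=O)O1
A6 | alternative 3 | 2,2-bis(3-methylbut-2-en-1-yl)cyclohexane-1,3,5-trione | CC(C)=CCC1(CC=C(C)C)C(=O)CC(=O)CC1=O
A7 | alternative 3 | 3,5-dihydroxy-2-(2-methylpropanoyl)-6,6-bis(3-methylbut-2-en-1-yl)cyclohexa-2,4-dien-1-one | CC(C)=CCC1(CC=C(C)C)C(=O)C(C(=O)C(C)C)=C(O)C=C1O
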